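## Retrosynthetic overview

1. After a final debenzylation, the flavanone C2–aryl bond is cut to an arylboronic acid on the dihydrobenzofuran and an achiral 5,7-dibenzyloxychromone. A catalyst-controlled 1,4-addition joins them and sets the third stereocentre.
2. The boronic acid comes from an aryl bromide. The CH2OH comes from a methyl ester, and the same hydride step frees the guaiacyl OH.
3. The trans-2-aryl-dihydrobenzofuran-3-carboxylate comes from a metal-free iodine(III) ring contraction (1,2-shift of the fused aryl ring) of an (R)-flavanone. C2 is carried over and C3 is set trans.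
4. The (R)-flavanone comes from an achiral 2'-hydroxychalcone by an organocatalytic enantioselective oxa-Michael cyclisation. This is the key step, the first stereocentre and the new method.
5. The chalcone comes from 3-benzyloxy-5-bromo-2-hydroxyacetophenone and vanillin isobutyrate. Ring order: sacrificial chromanone, then dihydrobenzofuran, then the final chromanone (brought in as a chromone).

Assumption: the sense of induction of the PyOx ligand (step 9) is assigned by analogy. Both antipodes of this ligand and of the IDPi catalyst (step 4) are available, and in each case the one that gives the drawn configuration is used.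

## Route

Step 1
Reactants: 1 2',3'-dihydroxyacetophenone
Product: 2 1-[3-(benzyloxy)-2-hydroxyphenyl]ethan-1-one
Conditions: BnBr (1.05 equiv), K2CO3 (1.1 equiv), acetone, reflux
Reagents that add atoms: benzyl bromide, BrCc1ccccc1
Why: Williamson etherification; the 2-OH is locked in a hydrogen bond to the acetyl C=O and is the less acidic and less nucleophilic phenol, so one equivalent of base and halide alkylates only the 3-OH.

Step 2
Reactants: 2 1-[3-(benzyloxy)-2-hydroxyphenyl]ethan-1-one
Product: 3 1-[3-(benzyloxy)-5-bromo-2-hydroxyphenyl]ethan-1-one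
Conditions: NBS (1.05 equiv), MeCN, 0 °C to rt
Reagents that add atoms: N-bromosuccinimide, O=C1CCC(=O)N1Br
Why: Electrophilic aromatic bromination; the free phenol directs to its only open ortho/para site (C5, also meta to the acetyl group), which places the later coupling handle para to the future ring oxygen.

Step 3
Reactants: 3 1-[3-(benzyloxy)-5-bromo-2-hydroxyphenyl]ethan-1-one; 4 vanillin isobutyrate (4-formyl-2-methoxyphenyl 2-methylpropanoate)
Product: 5 4-{(E)-3-[3-(benzyloxy)-5-bromo-2-hydroxyphenyl]-3-oxoprop-1-en-1-yl}-2-methoxyphenyl 2-methylpropanoate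
Conditions: BF3·OEt2 (1.0 equiv), 1,4-dioxane, rt; H2O quench
Reagents that add atoms: none
Why: Lewis-acid-mediated Claisen–Schmidt (aldol) condensation through the boron-chelated enol of the o-hydroxyketone; the non-basic medium keeps the aryl ester intact and dehydration gives the E-enone.

Step 4
Reactants: 5 4-{(E)-3-[3-(benzyloxy)-5-bromo-2-hydroxyphenyl]-3-oxoprop-1-en-1-yl}-2-methoxyphenyl 2-methylpropanoate
Product: 6 4-[(2R)-8-(benzyloxy)-6-bromo-4-oxochroman-2-yl]-2-methoxyphenyl 2-methylpropanoate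
Conditions: imidodiphosphorimidate (IDPi, bulky 3,3'-aryl groups, N-triflyl core; 5 mol% of the antipode that gives the (R)-flavanone), toluene, −10 °C, stopped at about 85% conversion; one recrystallisation
Reagents that add atoms: none
Why: Proposed new method: enantioselective 6-endo-trig oxa-Michael cycloisomerisation of an unactivated 2'-hydroxychalcone under a confined, strong chiral Brønsted acid; the IDPi protonates the enone C=O (breaking the 2'-OH···O=C chelate), the hydroxyallyl cation sits as a contact ion pair in the chiral pocket, and the anion accepts the phenol proton while O attacks one face of Cβ, setting C2 as R, and because the counter-anion is non-basic the E1cB retro-reaction that erodes ee under amine catalysis is suppressed, while the 4-acyloxy group disfavours SN1 ionisation at C2; the closest known reaction types are the racemic Brønsted-acid chalcone-to-flavanone isomerisation, IDPi-catalysed Nazarov cyclisation of simple divinyl ketones and intramolecular hydroalkoxylation, and thiourea-catalysed oxa-Michael cyclisation of ester-activated chalcones.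

Step 5
Reactants: 6 4-[(2R)-8-(benzyloxy)-6-bromo-4-oxochroman-2-yl]-2-methoxyphenyl 2-methylpropanoate
Product: 8 methyl (2R,3R)-7-(benzyloxy)-5-bromo-2-[4-(isobutyryloxy)-3-methoxyphenyl]-2,3-dihydrobenzofuran-3-carboxylate, via 4-methoxy-2H-chromene enol ether 7 (not isolated)
Conditions: PhI(OAc)2 (1.2 equiv), H2SO4 (cat.), HC(OMe)3, 0 °C to rt
Reagents that add atoms: trimethyl orthoformate, COC(OC)OC
Why: Hypervalent-iodine oxidative ring contraction of a flavanone (the cyclic case of the aryl ketone to α-aryl ester 1,2-aryl shift): the iodane attacks enol ether 7 at C3 anti to the 2-aryl group, the equatorial C–I bond is antiperiplanar to C4–C4a, and the fused aryl ring migrates with inversion, so C2 is untouched, the new C3 centre is trans (2R,3R), and the acyloxy group keeps the 2-aryl ring from migrating (isoflavone pathway).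

Step 6
Reactants: 8 methyl (2R,3R)-7-(benzyloxy)-5-bromo-2-[4-(isobutyryloxy)-3-methoxyphenyl]-2,3-dihydrobenzofuran-3-carboxylate
Product: 9 4-[(2R,3S)-7-(benzyloxy)-5-bromo-3-(hydroxymethyl)-2,3-dihydrobenzofuran-2-yl]-2-methoxyphenol
Conditions: LiAlH4 (2.5 equiv), THF, −10 to 0 °C; aqueous work-up
Reagents that add atoms: none
Why: Hydride reduction of both esters; the methyl ester is reduced faster than its α-proton is removed, the aryl isobutyrate is cleaved in the same operation, ArBr and the benzyl ether survive at or below 0 °C, and no centre is touched (3R becomes 3S only through CIP ranking).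

Step 7
Reactants: 9 4-[(2R,3S)-7-(benzyloxy)-5-bromo-3-(hydroxymethyl)-2,3-dihydrobenzofuran-2-yl]-2-methoxyphenol
Product: 10 [(2R,3S)-7-(benzyloxy)-2-(4-hydroxy-3-methoxyphenyl)-3-(hydroxymethyl)-2,3-dihydrobenzofuran-5-yl]boronic acid
Conditions: XPhos Pd G2 (2 mol%), XPhos (4 mol%), B2(OH)4 (3 equiv), KOAc (3 equiv), EtOH, 80 °C
Reagents that add atoms: tetrahydroxydiboron, OB(O)B(O)O
Why: Miyaura-type Pd-catalysed borylation of the aryl bromide gives the boronic acid directly, and the weak acetate base tolerates the free phenol and alcohol.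

Step 8
Reactants: 11 5,7-dihydroxy-4H-chromen-4-one
Product: 12 5,7-bis(benzyloxy)-4H-chromen-4-one
Conditions: BnBr (2.5 equiv), K2CO3 (3 equiv), DMF, 70 °C
Reagents that add atoms: benzyl bromide, BrCc1ccccc1
Why: Double Williamson etherification; warm DMF is enough to alkylate the chelated 5-OH as well.

Step 9
Reactants: 10 [(2R,3S)-7-(benzyloxy)-2-(4-hydroxy-3-methoxyphenyl)-3-(hydroxymethyl)-2,3-dihydrobenzofuran-5-yl]boronic acid; 12 5,7-bis(benzyloxy)-4H-chromen-4-one
Product: 13 (2S)-5,7-bis(benzyloxy)-2-[(2R,3S)-7-(benzyloxy)-2-(4-hydroxy-3-methoxyphenyl)-3-(hydroxymethyl)-2,3-dihydrobenzofuran-5-yl]chroman-4-one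
Conditions: Pd(OCOCF3)2 (10 mol%), (R)-t-BuPyOx (12 mol%), NH4PF6 (30 mol%), H2O (5 equiv), ClCH2CH2Cl, 60 °C; 12 used in 1.5-fold excess
Reagents that add atoms: none
Why: Pd(II)/pyridine-oxazoline asymmetric conjugate addition of an arylboronic acid to a chromone (transmetalation, ligand-controlled carbopalladation of one C2=C3 face, protonolysis) sets C2 as S under catalyst control, the remote centres do not interfere, and the base-free medium avoids retro-oxa-Michael opening.

Step 10
Reactants: 13 (2S)-5,7-bis(benzyloxy)-2-[(2R,3S)-7-(benzyloxy)-2-(4-hydroxy-3-methoxyphenyl)-3-(hydroxymethyl)-2,3-dihydrobenzofuran-5-yl]chroman-4-one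
Product: 14 silyhermin B
Conditions: H2 (1 atm), 10% Pd/C, EtOAc–MeOH, rt
Reagents that add atoms: none
Why: Catalytic hydrogenolysis of the three benzyl aryl ethers under neutral conditions does not epimerise the flavanone, and the ring benzylic C–O bonds of the dihydrobenzofuran and chromanone cleave much more slowly.

## Compound list

1 | 2',3'-dihydroxyacetophenone | CC(=O)c1cccc(O)c1O | starting material
2 | 1-[3-(benzyloxy)-2-hydroxyphenyl]ethan-1-one | CC(=O)c1cccc(OCc2ccccc2)c1O | intermediate
3 | 1-[3-(benzyloxy)-5-bromo-2-hydroxyphenyl]ethan-1-one | CC(=O)c1cc(Br)cc(OCc2ccccc2)c1O | intermediate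
4 | vanillin isobutyrate | CC(C)C(=O)Oc1ccc(C=O)cc1OC | starting material
5 | (E)-2'-hydroxychalcone (3'-OBn, 5'-Br, 4-isobutyryloxy, 3-OMe) | CC(C)C(=O)Oc1ccc(/C=C/C(=O)c2cc(Br)cc(OCc3ccccc3)c2O)cc1OC | intermediate
6 | (2R)-flavanone (8-OBn, 6-Br, 4'-isobutyryloxy, 3'-OMe) | O=C1C[C@H](c2ccc(OC(=O)C(C)C)c(OC)c2)Oc2c(OCc3ccccc3)cc(Br)cc21 | intermediate
7 | (2R)-4-methoxy-2H-chromene enol ether of 6 | COC1=C[C@H](c2ccc(OC(=O)C(C)C)c(OC)c2)Oc2c(OCc3ccccc3)cc(Br)cc21 | intermediate (not isolated)
8 | methyl (2R,3R)-trans-2-aryl-7-(benzyloxy)-5-bromo-2,3-dihydrobenzofuran-3-carboxylate | COc1cc([C@@H]2Oc3c(OCc4ccccc4)cc(Br)cc3[C@H]2C(=O)OC)ccc1OC(=O)C(C)C | intermediate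
9 | (2R,3S)-bromo diol-phenol | COc1cc([C@@H]2Oc3c(OCc4ccccc4)cc(Br)cc3[C@H]2CO)ccc1O | intermediate
10 | (2R,3S)-dihydrobenzofuran-5-ylboronic acid | COc1cc([C@@H]2Oc3c(OCc4ccccc4)cc(B(O)O)cc3[C@H]2CO)ccc1O | intermediate
11 | 5,7-dihydroxy-4H-chromen-4-one | O=c1ccoc2cc(O)cc(O)c12 | starting material
12 | 5,7-bis(benzyloxy)-4H-chromen-4-one | O=c1ccoc2cc(OCc3ccccc3)cc(OCc3ccccc3)c12 | intermediate
13 | tri-O-benzyl silyhermin B | COc1cc([C@@H]2Oc3c(OCc4ccccc4)cc([C@@H]4CC(=O)c5c(OCc6ccccc6)cc(OCc6ccccc6)cc5O4)cc3[C@H]2CO)ccc1O | intermediate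
14 | silyhermin B | COc1cc([C@@H]2Oc3c(O)cc([C@@H]4CC(=O)c5c(O)cc(O)cc5O4)cc3[C@H]2CO)ccc1O | target

## Step count and risks

Total steps: 10. Longest linear sequence: 9 (steps 1–7, 9 and 10). Step 8 is a one-step side branch.

**Step 4 (new method).** The risks are low turnover or low ee, and erosion of ee as the chalcone/flavanone equilibrium is approached.
- The fallback sets out from 3 and returns at 6, and uses known chemistry.
- C-acylation of the lithium dianion of 3 with Boc2O (LiHMDS, THF, −78 °C) gives tert-butyl 3-[3-(benzyloxy)-5-bromo-2-hydroxyphenyl]-3-oxopropanoate F1.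
- Knoevenagel condensation of F1 with 4 (cat. piperidine/AcOH, toluene, molecular sieves) gives the alkylidene β-keto ester tert-butyl 2-[3-(benzyloxy)-5-bromo-2-hydroxybenzoyl]-3-[4-(isobutyryloxy)-3-methoxyphenyl]prop-2-enoate F2.
- The established cinchona-thiourea oxa-Michael cyclisation of such ester-activated chalcones (10 mol%, toluene, −25 °C) gives tert-butyl (2R)-8-(benzyloxy)-6-bromo-2-[4-(isobutyryloxy)-3-methoxyphenyl]-4-oxochromane-3-carboxylate F3.
- TsOH at 80 °C in the same pot removes the tert-butyl ester by decarboxylation and delivers 6.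

**Step 5.** The risks are competing 2-aryl migration (isoflavone), 3-methoxylation, flavone formation, and slow migration of the brominated ring.
- The fallback sets out from 6 and returns at 8. It replaces the cationic iodine(III) shift by a carbene (Wolff) ring contraction.
- LiHMDS with CF3CO2CH2CF3 at −78 °C gives the (2R)-3-(trifluoroacetyl)flavanone F4.
- MsN3, Et3N and H2O in MeCN then give the (2S)-3-diazoflavanone F5. It has the same spatial arrangement at C2; only the descriptor changes.
- Irradiation in MeOH contracts the ring through the ketene to 8 together with its cis isomer, the methyl (2R,3S)-carboxylate F6.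
- Catalytic DBU in toluene equilibrates F6 to trans 8.

**Step 9.** The risks are a sluggish 5-alkoxychromone, protodeboronation of the electron-rich boronic acid, and interference from the free phenol.
- The fallback sets out from 9 and returns at 13. It forms the C–O bond instead of the C–C bond.
- Pd-catalysed formylation of 9 (Pd(OAc)2, di(1-adamantyl)-n-butylphosphine, CO/H2, TMEDA, toluene, 100 °C) gives (2R,3S)-7-(benzyloxy)-2-(4-hydroxy-3-methoxyphenyl)-3-(hydroxymethyl)-2,3-dihydrobenzofuran-5-carbaldehyde F7.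
- Commercial 2',4'-bis(benzyloxy)-6'-hydroxyacetophenone is C-acylated (LiHMDS, Boc2O) to tert-butyl 3-[2,4-bis(benzyloxy)-6-hydroxyphenyl]-3-oxopropanoate F8.
- Knoevenagel condensation of F7 with F8 gives the alkylidene β-keto ester F9.
- The pseudo-enantiomeric cinchona-thiourea cyclises F9 to the (2S)-chromanone-3-carboxylate F10.
- TsOH at 80 °C decarboxylates F10 to 13.

## Further compounds

F1 | step 4 | tert-butyl 3-[3-(benzyloxy)-5-bromo-2-hydroxyphenyl]-3-oxopropanoate | CC(C)(C)OC(=O)CC(=O)c1cc(Br)cc(OCc2ccccc2)c1O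
F2 | step 4 | tert-butyl 2-[3-(benzyloxy)-5-bromo-2-hydroxybenzoyl]-3-[4-(isobutyryloxy)-3-methoxyphenyl]prop-2-enoate (E/Z mixture) | CC(C)C(=O)Oc1ccc(C=C(C(=O)OC(C)(C)C)C(=O)c2cc(Br)cc(OCc3ccccc3)c2O)cc1OC
F3 | step 4 | tert-butyl (2R)-8-(benzyloxy)-6-bromo-2-[4-(isobutyryloxy)-3-methoxyphenyl]-4-oxochromane-3-carboxylate (C3 epimerisable) | O=C1C(C(=O)OC(C)(C)C)[C@H](c2ccc(OC(=O)C(C)C)c(OC)c2)Oc2c(OCc3ccccc3)cc(Br)cc21
F4 | step 5 | (2R)-3-(trifluoroacetyl)flavanone derived from 6 (C3 epimerisable) | O=C1C(C(=O)C(F)(F)F)[C@H](c2ccc(OC(=O)C(C)C)c(OC)c2)Oc2c(OCc3ccccc3)cc(Br)cc21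
F5 | step 5 | (2S)-3-diazoflavanone derived from 6 | O=C1C(=[N+]=[N-])[C@H](c2ccc(OC(=O)C(C)C)c(OC)c2)Oc2c(OCc3ccccc3)cc(Br)cc21
F6 | step 5 | methyl (2R,3S)-cis-7-(benzyloxy)-5-bromo-2-[4-(isobutyryloxy)-3-methoxyphenyl]-2,3-dihydrobenzofuran-3-carboxylate | COc1cc([C@@H]2Oc3c(OCc4ccccc4)cc(Br)cc3[C@@H]2C(=O)OC)ccc1OC(=O)C(C)C
F7 | step 9 | (2R,3S)-7-(benzyloxy)-2-(4-hydroxy-3-methoxyphenyl)-3-(hydroxymethyl)-2,3-dihydrobenzofuran-5-carbaldehyde | COc1cc([C@@H]2Oc3c(OCc4ccccc4)cc(C=O)cc3[C@H]2CO)ccc1O
F8 | step 9 | tert-butyl 3-[2,4-bis(benzyloxy)-6-hydroxyphenyl]-3-oxopropanoate | CC(C)(C)OC(=O)CC(=O)c1c(O)cc(OCc2ccccc2)cc1OCc1ccccc1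
F9 | step 9 | alkylidene β-keto ester from F7 and F8 (E/Z mixture) | COc1cc([C@@H]2Oc3c(OCc4ccccc4)cc(C=C(C(=O)OC(C)(C)C)C(=O)c4c(O)cc(OCc5ccccc5)cc4OCc4ccccc4)cc3[C@H]2CO)ccc1O
F10 | step 9 | tert-butyl (2S)-5,7-bis(benzyloxy)-2-[(2R,3S)-dihydrobenzofuran-5-yl]-4-oxochromane-3-carboxylate (C3 epimerisable) | COc1cc([C@@H]2Oc3c(OCc4ccccc4)cc([C@@H]4C(C(=O)OC(C)(C)C)C(=O)c5c(OCc6ccccc6)cc(OCc6ccccc6)cc5O4)cc3[C@H]2CO)ccc1O
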